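**Plan**

- Retrosynthesis: the C6–O acyl bond, the epoxide oxygen on C8/C9 and the C4–isopropyl bond are removed first, and the C6 oxygen and C5 hydrogen are traced back to a C5=C6 alkene, which leaves a 10-PMB-oxy-dauca-5,8-dien-4-one. Ring B is then cut at C1–C10 with C6–C8 re-closed to a cyclopropane, and finally the C5–C6 bond to 3-methylcyclopentenone and the C7 methylene are cut.
- Enabling feature: in ring B (C1, C5–C10) the C7 methylene lies between C8=C9 (epoxide precursor) and C5=C6 (latent C6 oxygen), and opposite it the C1–C10 bond joins the methyl-bearing quaternary carbon to the carbinol carbon. This is the cyclohepta-1,4-diene pattern that a cis-divinylcyclopropane rearrangement delivers.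
- Forward: the cyclopropane is made first (steps 1–5), ring A is attached as an intact cyclopentenone (steps 6–7), ring B closes in the Cope step (step 8), and oxygenation and acylation follow (steps 9–16).
- Stereochemistry: the asymmetric cyclopropanation sets the absolute configuration, which the boat transition state relays to C1 and C10. C4 comes from addition anti to the C1 methyl, C5 and C6 from C4-hydroxyl-directed epoxidation, radical opening and directed reduction, and the epoxide from direction by the C10 hydroxyl.

Key step: step 8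

Remark: daucane numbering is used (ring A = C1–C5, ring B = C1, C5–C10; C1 bears the angular methyl, C4 the isopropyl group); β is the face of the C1 methyl, α the opposite face; PMB = 4-methoxybenzyl.

**Step 1**
Reactants: 1 propargyl alcohol
Product: 3 (Z)-3-iodo-2-methylprop-2-en-1-ol, via vinylmagnesium alkoxide 2 (not isolated)
Conditions: MeMgBr (2.5 equiv), CuI (10 mol%), THF, −10 °C to rt; then I2, −20 °C to rt
Reagents that add atoms: methylmagnesium bromide C[Mg]Br; iodine II
Why: Copper-catalysed anti carbomagnesiation of the propargylic alkoxide puts the methyl group on C2 and magnesium on C3 inside a five-membered chelate, and iodinolysis with retention gives the Z iodoalkene whose geometry later becomes the cis relationship on the cyclopropane.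

**Step 2**
Reactants: 3 (Z)-3-iodo-2-methylprop-2-en-1-ol
Product: 4 [(1R,2R)-2-iodo-1-methylcyclopropyl]methanol
Conditions: Zn(CH2I)2·DME (from Et2Zn, CH2I2, DME), (4R,5R)-2-butyl-N,N,N′,N′-tetramethyl-1,3,2-dioxaborolane-4,5-dicarboxamide (1.2 equiv), CH2Cl2, −10 °C to rt
Reagents that add atoms: diiodomethane ICI
Why: Charette asymmetric Simmons–Smith cyclopropanation, in which the zinc alkoxide of 3 bound to the (R,R)-dioxaborolane directs the carbenoid to one alkene face (the face that turns cinnamyl alcohol into its (1S,2S)-cyclopropylmethanol with this ligand) and the stereospecific syn transfer of CH2 sets both cyclopropane centres with iodine cis to the hydroxymethyl group.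

**Step 3**
Reactants: 4 [(1R,2R)-2-iodo-1-methylcyclopropyl]methanol
Product: 5 (1R,2R)-2-iodo-1-methylcyclopropane-1-carbaldehyde
Conditions: Dess–Martin periodinane, NaHCO3, CH2Cl2, 0 °C to rt
Reagents that add atoms: none
Why: Dess–Martin oxidation of a primary alcohol under buffered conditions, where the quaternary α-carbon excludes epimerisation of the aldehyde.

**Step 4**
Reactants: 5 (1R,2R)-2-iodo-1-methylcyclopropane-1-carbaldehyde
Product: 6 (1R,2R)-1-iodo-2-[(E)-2-iodoethenyl]-2-methylcyclopropane
Conditions: CrCl2 (6 equiv), CHI3 (2 equiv), dioxane/THF, 0 °C to rt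
Reagents that add atoms: iodoform IC(I)I
Why: Takai iodoolefination through the geminal dichromium reagent, which adds to the hindered aldehyde and eliminates to the E alkenyl iodide, while the cyclopropyl C–I bond is not reduced by CrCl2.

**Step 5**
Reactants: 6 (1R,2R)-1-iodo-2-[(E)-2-iodoethenyl]-2-methylcyclopropane; 7 4-methoxybenzyl alcohol
Product: 8 (1R,2R)-1-iodo-2-{(E)-2-[(4-methoxyphenyl)methoxy]ethenyl}-2-methylcyclopropane
Conditions: CuI (10 mol%), 3,4,7,8-tetramethyl-1,10-phenanthroline (20 mol%), Cs2CO3, toluene, 80 °C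
Reagents that add atoms: none
Why: Copper-catalysed Ullmann-type C–O coupling of an alkenyl iodide with an alcohol keeps the E geometry and should leave the cyclopropyl iodide alone, because that C–I bond reacts far more slowly with the copper alkoxide.

**Step 6**
Reactants: 9 3-methylcyclopent-2-en-1-one
Product: 10 2-iodo-3-methylcyclopent-2-en-1-one
Conditions: I2, pyridine, CH2Cl2, rt
Reagents that add atoms: iodine II
Why: α-Iodination of an enone with iodine and pyridine (amine conjugate addition, iodination of the enolate, elimination) is the standard route to 2-iodocycloalkenones.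

**Step 7**
Reactants: 8 (1R,2R)-1-iodo-2-{(E)-2-[(4-methoxyphenyl)methoxy]ethenyl}-2-methylcyclopropane; 10 2-iodo-3-methylcyclopent-2-en-1-one
Product: 13 3-methyl-2-[(1R,2S)-2-{(E)-2-[(4-methoxyphenyl)methoxy]ethenyl}-2-methylcyclopropyl]cyclopent-2-en-1-one, via cyclopropyllithium 11 (not isolated), via cyclopropylzinc chloride 12 (not isolated)
Conditions: t-BuLi (2.1 equiv), Et2O, −78 °C; ZnCl2, THF, −78 to 0 °C; then 10, Pd2(dba)3 (2.5 mol%), SPhos (10 mol%), THF, rt
Reagents that add atoms: none
Why: Lithium–iodine exchange and transmetalation to zinc retain configuration at the cyclopropyl carbon, and the Negishi coupling with the α-iodoenone (fast oxidative addition to zerovalent palladium) also proceeds with retention, so the enone and the enol ether arm stay cis, and room temperature should allow 13 to be isolated before it rearranges.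

**Step 8**
Reactants: 13 3-methyl-2-[(1R,2S)-2-{(E)-2-[(4-methoxyphenyl)methoxy]ethenyl}-2-methylcyclopropyl]cyclopent-2-en-1-one
Product: 14 (1S,10R)-10-[(4-methoxyphenyl)methoxy]dauca-5,8-dien-4-one
Conditions: toluene (degassed), 110 °C, sealed tube
Reagents that add atoms: none
Why: Heating 13 should trigger a concerted [3,3]-sigmatropic shift of the cis-1,2-dialkenylcyclopropane in which the strained C6–C8 bond breaks while the C1–C10 bond forms between the β-carbon of the enone and the oxygen-bearing alkene terminus, the π-bonds moving to C5=C6 and C8=C9. The closest known reaction type is the thermal cis-divinylcyclopropane to cyclohepta-1,4-diene Cope rearrangement, which accepts cycloalkenyl partners and heteroatom-substituted termini. Ring B closes through a boat-shaped six-centre array by C1–C10 bond formation, a four-atom ring expansion of the cyclopropane and the only pericyclic mode that can give two cis ring alkenes. C1 and C10 are set together: in the boat the ring CH2 of the enone (C2) and the E-placed PMB-oxy group point outward and the enone methyl and H10 point inward, so O10 ends up trans to the C1 methyl, and the absolute sense is transferred from the two cyclopropane centres made in step 2. The step needs the cis cyclopropane and the E enol ether to be intact, which the stereospecific steps 1, 2, 5 and 7 secure, and a temperature high enough for the inward methyl but below that of cyclopropane stereomutation. Release of cyclopropane strain with the enone conjugation kept makes the rearrangement irreversible.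

**Step 9**
Reactants: 14 (1S,10R)-10-[(4-methoxyphenyl)methoxy]dauca-5,8-dien-4-one
Product: 15 (1S,4R,10R)-10-[(4-methoxyphenyl)methoxy]dauca-5,8-dien-4-ol
Conditions: i-PrMgCl (3 equiv), CeCl3 (3 equiv), THF, −78 to −40 °C
Reagents that add atoms: isopropylmagnesium chloride CC(C)[Mg]Cl
Why: Organocerium 1,2-addition suppresses enolisation and conjugate addition and is expected on the α face of the nearly planar 2-alkylidenecyclopentanone, anti to the pseudoaxial C1 methyl (C10 lies pseudoequatorial in the boat-shaped ring B), which places isopropyl α and the C4 hydroxyl β.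

**Step 10**
Reactants: 15 (1S,4R,10R)-10-[(4-methoxyphenyl)methoxy]dauca-5,8-dien-4-ol
Product: 16 (1R,4R,5S,6R,10R)-5,6-epoxy-10-[(4-methoxyphenyl)methoxy]dauc-8-en-4-ol
Conditions: VO(acac)2 (5 mol%), t-BuOOH (1.5 equiv), CH2Cl2, 0 °C
Reagents that add atoms: tert-butyl hydroperoxide CC(C)(C)OO
Why: Vanadium-catalysed hydroxyl-directed (Sharpless) epoxidation of an allylic alcohol delivers oxygen to C5=C6 on the face of the C4 hydroxyl (β), and the C8=C9 alkene, whose allylic oxygen is blocked as the PMB ether, is not activated.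

**Step 11**
Reactants: 16 (1R,4R,5S,6R,10R)-5,6-epoxy-10-[(4-methoxyphenyl)methoxy]dauc-8-en-4-ol
Product: 17 (1S,4R,5S,6R,10R)-10-[(4-methoxyphenyl)methoxy]dauc-8-ene-4,6-diol
Conditions: Cp2TiCl2 (3 equiv), Zn dust, THF, rt; then 16, 1,4-cyclohexadiene (10 equiv), rt
Reagents that add atoms: none
Why: RajanBabu–Nugent reductive epoxide opening, in which Cp2TiCl (trivalent titanium) cleaves the C5–O bond homolytically to the tertiary C5 radical while the C6–O bond keeps its β configuration, and hydrogen-atom transfer from 1,4-cyclohexadiene is expected on the α face of C5, away from the titanium alkoxide on C6, the C4 oxygen and the C1 methyl, which gives the trans ring fusion.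

**Step 12**
Reactants: 17 (1S,4R,5S,6R,10R)-10-[(4-methoxyphenyl)methoxy]dauc-8-ene-4,6-diol
Product: 18 (1S,4R,5R,10R)-4-hydroxy-10-[(4-methoxyphenyl)methoxy]dauc-8-en-6-one
Conditions: Dess–Martin periodinane, NaHCO3, CH2Cl2, 0 °C
Reagents that add atoms: none
Why: Dess–Martin oxidation converts only the secondary C6 alcohol, and the buffered neutral medium avoids epimerisation at C5, conjugation of the β,γ-alkene and dehydration of the tertiary aldol.

**Step 13**
Reactants: 18 (1S,4R,5R,10R)-4-hydroxy-10-[(4-methoxyphenyl)methoxy]dauc-8-en-6-one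
Product: 19 (1S,4R,5S,6S,10R)-10-[(4-methoxyphenyl)methoxy]dauc-8-ene-4,6-diol
Conditions: Me4NBH(OAc)3 (5 equiv), MeCN/AcOH, −30 °C
Reagents that add atoms: none
Why: Evans–Saksena hydroxyl-directed reduction, in which the C4 hydroxyl exchanges onto boron and the alkoxyborohydride delivers hydride intramolecularly to the β face of the C6 carbonyl to give the 6α-alcohol, while free triacetoxyborohydride does not reduce the ketone.

**Step 14**
Reactants: 19 (1S,4R,5S,6S,10R)-10-[(4-methoxyphenyl)methoxy]dauc-8-ene-4,6-diol; 20 angelic acid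
Product: 22 (1S,4R,5S,6S,10R)-4-hydroxy-10-[(4-methoxyphenyl)methoxy]dauc-8-en-6-yl (Z)-2-methylbut-2-enoate, via mixed anhydride 21 (not isolated)
Conditions: 20, 2,4,6-trichlorobenzoyl chloride, Et3N, toluene, rt; then 19, 80 °C
Reagents that add atoms: none
Why: Yamaguchi-type mixed-anhydride esterification without a nucleophilic amine catalyst acylates the secondary C6 hydroxyl and not the hindered tertiary C4 hydroxyl, and avoids the Z to E isomerisation that turns angelates into tiglates.

**Step 15**
Reactants: 22 (1S,4R,5S,6S,10R)-4-hydroxy-10-[(4-methoxyphenyl)methoxy]dauc-8-en-6-yl (Z)-2-methylbut-2-enoate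
Product: 23 (1S,4R,5S,6S,10R)-4,10-dihydroxydauc-8-en-6-yl (Z)-2-methylbut-2-enoate
Conditions: DDQ (1.3 equiv), CH2Cl2/pH 7 buffer, 0 °C
Reagents that add atoms: none
Why: Oxidative PMB ether cleavage by DDQ (hydride abstraction to the oxocarbenium ion, then hydrolysis) under buffered conditions leaves the ester, both alkenes and the tertiary alcohol untouched.

**Step 16**
Reactants: 23 (1S,4R,5S,6S,10R)-4,10-dihydroxydauc-8-en-6-yl (Z)-2-methylbut-2-enoate
Product: 24 target
Conditions: VO(acac)2 (5 mol%), t-BuOOH (1.5 equiv), CH2Cl2, 0 °C to rt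
Reagents that add atoms: tert-butyl hydroperoxide CC(C)(C)OO
Why: Vanadium-catalysed hydroxyl-directed epoxidation of the cyclic allylic alcohol delivers oxygen to C8=C9 on the face of the C10 hydroxyl (cis delivery is the rule for cyclohept-2-enols), giving the 8α,9α-epoxide, and the electron-poor angelate alkene does not react.

**Compound list**

1 | propargyl alcohol | C#CCO | starting material
2 | bromomagnesium (Z)-3-(bromomagnesio)-2-methylprop-2-en-1-olate (vinylmagnesium alkoxide) | Br[Mg]/C=C(/C)CO[Mg]Br | intermediate
3 | (Z)-3-iodo-2-methylprop-2-en-1-ol | I/C=C(/C)CO | intermediate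
4 | [(1R,2R)-2-iodo-1-methylcyclopropyl]methanol | I[C@@H]1C[C@]1(C)CO | intermediate
5 | (1R,2R)-2-iodo-1-methylcyclopropane-1-carbaldehyde | I[C@@H]1C[C@]1(C)C=O | intermediate
6 | (1R,2R)-1-iodo-2-[(E)-2-iodoethenyl]-2-methylcyclopropane | I[C@@H]1C[C@]1(C)/C=C/I | intermediate
7 | 4-methoxybenzyl alcohol | COc1ccc(CO)cc1 | starting material
8 | (1R,2R)-1-iodo-2-{(E)-2-[(4-methoxyphenyl)methoxy]ethenyl}-2-methylcyclopropane | I[C@@H]1C[C@]1(C)/C=C/OCc1ccc(OC)cc1 | intermediate
9 | 3-methylcyclopent-2-en-1-one | CC1=CC(=O)CC1 | starting material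
10 | 2-iodo-3-methylcyclopent-2-en-1-one | CC1=C(I)C(=O)CC1 | intermediate
11 | cyclopropyllithium derived from 8 (lithium in place of iodine, configuration retained) | [Li][C@@H]1C[C@]1(C)/C=C/OCc1ccc(OC)cc1 | intermediate
12 | cyclopropylzinc chloride derived from 11 (configuration retained) | Cl[Zn][C@@H]1C[C@]1(C)/C=C/OCc1ccc(OC)cc1 | intermediate
13 | 3-methyl-2-[(1R,2S)-2-{(E)-2-[(4-methoxyphenyl)methoxy]ethenyl}-2-methylcyclopropyl]cyclopent-2-en-1-one (enone and enol ether arm cis) | CC1=C(C(=O)CC1)[C@@H]2C[C@]2(C)/C=C/OCc3ccc(OC)cc3 | intermediate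
14 | (1S,10R)-10-[(4-methoxyphenyl)methoxy]dauca-5,8-dien-4-one (10α-OPMB, 1β-methyl) | C=1CC(C)=C[C@@H](OCc3ccc(OC)cc3)[C@@]2(C)CCC(=O)C=12 | intermediate
15 | (1S,4R,10R)-10-[(4-methoxyphenyl)methoxy]dauca-5,8-dien-4-ol (4β-OH, 4α-isopropyl) | C=1CC(C)=C[C@@H](OCc3ccc(OC)cc3)[C@@]2(C)CC[C@@](O)(C(C)C)C=12 | intermediate
16 | (1R,4R,5S,6R,10R)-5,6-epoxy-10-[(4-methoxyphenyl)methoxy]dauc-8-en-4-ol (5β,6β-epoxide) | [C@@H]12CC(C)=C[C@@H](OCc3ccc(OC)cc3)[C@@]3(C)CC[C@@](O)(C(C)C)[C@]31O2 | intermediate
17 | (1S,4R,5S,6R,10R)-10-[(4-methoxyphenyl)methoxy]dauc-8-ene-4,6-diol (5α-H, 6β-OH) | O[C@@H]1CC(C)=C[C@@H](OCc3ccc(OC)cc3)[C@@]2(C)CC[C@@](O)(C(C)C)[C@H]12 | intermediate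
18 | (1S,4R,5R,10R)-4-hydroxy-10-[(4-methoxyphenyl)methoxy]dauc-8-en-6-one (5α-H) | O=C1CC(C)=C[C@@H](OCc3ccc(OC)cc3)[C@@]2(C)CC[C@@](O)(C(C)C)[C@H]12 | intermediate
19 | (1S,4R,5S,6S,10R)-10-[(4-methoxyphenyl)methoxy]dauc-8-ene-4,6-diol (6α-OH) | O[C@H]1CC(C)=C[C@@H](OCc3ccc(OC)cc3)[C@@]2(C)CC[C@@](O)(C(C)C)[C@H]12 | intermediate
20 | angelic acid, (Z)-2-methylbut-2-enoic acid | C/C=C(/C)C(=O)O | starting material
21 | (Z)-2-methylbut-2-enoic 2,4,6-trichlorobenzoic anhydride | C/C=C(/C)C(=O)OC(=O)c1c(Cl)cc(Cl)cc1Cl | intermediate
22 | (1S,4R,5S,6S,10R)-4-hydroxy-10-[(4-methoxyphenyl)methoxy]dauc-8-en-6-yl (Z)-2-methylbut-2-enoate | C/C=C(/C)C(=O)O[C@H]1CC(C)=C[C@@H](OCc3ccc(OC)cc3)[C@@]2(C)CC[C@@](O)(C(C)C)[C@H]12 | intermediate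
23 | (1S,4R,5S,6S,10R)-4,10-dihydroxydauc-8-en-6-yl (Z)-2-methylbut-2-enoate | C/C=C(/C)C(=O)O[C@H]1CC(C)=C[C@@H](O)[C@@]2(C)CC[C@@](O)(C(C)C)[C@H]12 | intermediate
24 | (1S,4R,5S,6S,8R,9S,10S)-8,9-epoxy-4,10-dihydroxydaucan-6-yl (Z)-2-methylbut-2-enoate | C/C=C(/C)C(=O)O[C@H]1C[C@@]2(C)O[C@H]2[C@@H](O)[C@@]2(C)CC[C@@](O)(C(C)C)[C@H]12 | target

**Step count and risks**

Total step count: 16. Longest linear sequence: 15 steps (steps 1–5 and 7–16 from propargyl alcohol; step 6 is the side branch).

The three steps most likely to fail: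

1. Step 9, facial selectivity of the isopropyl addition. The only control element is a 1,3-related quaternary centre, so the organocerium reagent may approach C4 syn to the C1 methyl or from both faces, and a wrong C4 hydroxyl would also misdirect the epoxidation of step 10. The fallback sets out from 14. Weitz–Scheffer epoxidation (t-BuOOH, DBU, CH2Cl2) is expected to add oxygen on the β face, because the α face of C6 is the concave side of the boat-shaped cycloheptadiene, and would give the epoxy ketone (1R,5S,6R,10R)-5,6-epoxy-10-[(4-methoxyphenyl)methoxy]dauc-8-en-4-one F1. Addition of i-PrMgCl/CeCl3 to this α,β-epoxy ketone should occur anti to the adjacent C5–O bond, so that C4 is controlled by a neighbouring group, and the product is 16, where the route is rejoined.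

2. Step 11, hydrogen-atom transfer to the C5 radical. Hydrogen may be delivered to the β face, which gives the cis-fused diol, or the radical may collapse by titanium-mediated β-elimination. The fallback sets out from 14 and passes through the epoxy ketone F1 described above. SmI2 (THF/MeOH, −78 °C) should cleave the C5–O bond next to the ketone, and protonation of the samarium enolate at C5 anti to the C1 methyl and the C6 alkoxide would give the trans-fused β-hydroxy ketone (1S,5S,6R,10R)-6-hydroxy-10-[(4-methoxyphenyl)methoxy]dauc-8-en-4-one F2. Addition of i-PrMgCl/CeCl3 to this saturated trans-fused ketone from the α face, anti to the axial C1 methyl, comes back to the route at 17.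

3. Step 7, the Negishi coupling. Transmetalation and reductive elimination between a hindered secondary cyclopropylzinc and a tetrasubstituted α-iodoenone may be slow, so that protonolysis of the organozinc or reduction and homocoupling of 10 take over. The fallback sets out from 8. Lithium–iodine exchange (t-BuLi, Et2O, −78 °C) and trapping with 2-isopropoxy-4,4,5,5-tetramethyl-1,3,2-dioxaborolane would give the isolable pinacol boronate 2-[(1R,2S)-2-{(E)-2-[(4-methoxyphenyl)methoxy]ethenyl}-2-methylcyclopropyl]-4,4,5,5-tetramethyl-1,3,2-dioxaborolane F3. Suzuki–Miyaura coupling of F3 with 10 (PdCl2(dppf), K3PO4, dioxane/H2O, 60 °C) proceeds with retention at the cyclopropyl carbon and comes back to the route at 13.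

Further compounds
F1 | step 9 | (1R,5S,6R,10R)-5,6-epoxy-10-[(4-methoxyphenyl)methoxy]dauc-8-en-4-one | [C@@H]12CC(C)=C[C@@H](OCc3ccc(OC)cc3)[C@@]3(C)CCC(=O)[C@]31O2
F2 | step 11 | (1S,5S,6R,10R)-6-hydroxy-10-[(4-methoxyphenyl)methoxy]dauc-8-en-4-one | O[C@@H]1CC(C)=C[C@@H](OCc3ccc(OC)cc3)[C@@]2(C)CCC(=O)[C@H]12
F3 | step 7 | 2-[(1R,2S)-2-{(E)-2-[(4-methoxyphenyl)methoxy]ethenyl}-2-methylcyclopropyl]-4,4,5,5-tetramethyl-1,3,2-dioxaborolane | CC1(C)OB(OC1(C)C)[C@@H]1C[C@]1(C)/C=C/OCc1ccc(OC)cc1
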